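No constant of this chemistry comes with the runs, but the earlier runs yield one rate that changes little with the charge.

| flask | starting material | second substrate | protic impurity | free enzyme | remark | time |
|---|---|---|---|---|---|---|
| east | 20 mM | 36 mM | 6 mM | 2 µM | run made earlier |  |
| south-east | 10 mM | 36 mM | 6 mM | 2 µM | run made earlier |  |
| west | 40 mM | 36 mM | 6 mM | 2 µM | run made earlier |  |
| epsilon | 20 mM (fed, over 50 h) | 36.0 mM | 6.00 mM | 2.0 µM | all else is in the flask from the start; the feed brings no volume worth counting | 2.5 d |
| eta | 20 mM | 36.0 mM (fed, over 50 h) | 6.00 mM | 2.0 µM | all else is in the flask from the start; the feed brings no volume worth counting | 2.5 d |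
| gamma | 20 mM | 36.0 mM | 6.00 mM | 2.0 µM | everything together at the start | 2.5 d |

| run | time / d | over-reaction product / % | target / % |
|---|---|---|---|
| east | 0.208 | 1.5 | 3.5 |
| east | 0.625 | 9.0 | 7.2 |
| east | 1.25 | 24.4 | 6.7 |
| east | 1.67 | 32.3 | 6.5 |
| east | 2.50 | 49.5 | 5.3 |
| south-east | 0.250 | 4.0 | 9.8 |
| south-east | 0.833 | 27.2 | 15.1 |
| south-east | 1.25 | 46.3 | 14.1 |
| south-east | 2.00 | 76.5 | 10.9 |
| south-east | 3.00 | 98.0 | 1.2 |
| west | 0.250 | 1.8 | 2.8 |
| west | 0.833 | 7.3 | 5.3 |
| west | 1.25 | 12.4 | 2.7 |
| west | 2.00 | 20.1 | 3.0 |
| west | 3.00 | 29.4 | 3.2 |

(standard deviation of a reading: 0.5 percentage points)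



- the flask with the highest amount of over-reaction product, in percent of the starting material charged ("all alike" if they lie within 1.5 percentage points) (epsilon / eta / gamma / all alike)
- final over-reaction product, as a percentage of the starting material charged, in epsilon
- final over-reaction product, as a percentage of the starting material charged, in eta
- final over-reaction product, as a percentage of the starting material charged, in gamma

Look at the two outer runs at 1.25 d: the south-east run has turned 46.3% of its charge into over-reaction product, the west run 12.4%, so the smaller charge shows the higher fraction. In powers of ten that ratio is 0.572, and the ratio of charges is 0.602. You can therefore treat the rate as zero order in starting material at these charges, up to that time. The east run gives 3.96 mM d⁻¹ for the delivery, the fraction of the charge made into over-reaction product per day times the charge.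

How fast is the start, and what slows it? Up to 0.625 d, the east run makes target and over-reaction product together at 0.259 d⁻¹ of its charge. In its last stretch it makes them at 0.193 d⁻¹, a factor 0.745. One second substrate per product would leave a share 0.696 at the end of the east run, so I let the rate follow second substrate, though these readings cannot exclude a decaying enzyme.

Gamma repeats the east run, so I take 49.5%. Epsilon's feed brings 0.480 d⁻¹ of the charge, more than 0.259 d⁻¹, so I put epsilon close behind gamma. In eta the fed share of second substrate averages 0.583 over the time, which is −0.234 in powers of ten. On my reckoning the accumulated slowing puts eta at 28.9%.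

The forecast names gamma, with 47.5% (44% to 50.5%) for epsilon, 38% (28% to 46%) for eta and 49.5% (48% to 51%) for gamma, noting that the slowing “may reflect falling second substrate, or enzyme decay”. My eta is lower than its figure.

The flasks give gamma as highest: epsilon 45.6%, eta 31.6%, gamma 49.2%.

    first complex → spent catalyst (k = 0.0150 h⁻¹)
    target → over-reaction product (k = 0.134 h⁻¹)
    second complex → free enzyme + target (k = 475 h⁻¹)
    second substrate + protic impurity → quenched reagent (k = 1.93 M⁻¹ h⁻¹)
    first complex → loaded enzyme + first product (k = 693 h⁻¹)
    second substrate + loaded enzyme ⇌ second complex (K = 13.0 M⁻¹, k = 3.60 × 10⁵ M⁻¹ h⁻¹)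
    starting material + free enzyme ⇌ first complex (K = 480 M⁻¹, k = 2.19 × 10⁶ M⁻¹ h⁻¹)

Eta's delivery, averaged over the time, comes to 2.53 mM d⁻¹, a factor 0.639 of the east run's, against my fed share of 0.583. Now take the neighbour: eta with 12 mM of starting material in place of 20 mM. The same delivery over 2.5 d makes 52.7% of that smaller charge. That neighbour gives 51.9% over-reaction product, with 37.6% of its starting material left.

The earlier runs and the new flask are simulated on assumed constants, noise included.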